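(The numbers in the tables are simulated with made-up constants.)

| setting | delta | gamma | theta | epsilon | north-east | south-west | north |
|---|---|---|---|---|---|---|---|
| substrate | 0.20 M | 0.20 M | 0.20 M | 0.20 M | 0.20 M | 0.20 M | 0.20 M (fed, over 3.0 min) |
| second nucleophile | 0.20 M | 0.20 M | 0.20 M | 0.20 M | 0.200 M | 0.200 M (fed, over 3.0 min) | 0.200 M |
| protic impurity | 0.20 M | 0.20 M | 0.20 M | 0.40 M | 0.200 M | 0.200 M | 0.200 M |
| solid first nucleophile | 0.24 M | 0.34 M | 0.53 M | 0.24 M | 0.240 M | 0.240 M | 0.240 M |
| remark | run made earlier | run made earlier | run made earlier | run made earlier | everything together at the start | all else is in the flask from the start; the feed brings no volume worth counting | all else is in the flask from the start; the feed brings no volume worth counting |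
| time |  |  |  |  | 15 min | 15 min | 15 min |

| run | time / min | solvolysis product / % | target / % | substrate / % |
|---|---|---|---|---|
| delta | 4.00 | 22.9 | 2.4 | 2.4 |
| delta | 8.00 | 27.6 | 3.2 | 0.9 |
| delta | 12.0 | 26.1 | 1.4 | 0 |
| delta | 15.0 | 27.6 | 1.2 | 0.3 |
| gamma | 3.00 | 19.7 | 3.0 | 4.7 |
| gamma | 6.00 | 26.1 | 2.2 | 0 |
| gamma | 10.0 | 26.9 | 2.6 | 0.2 |
| gamma | 12.0 | 28.0 | 1.5 | 0 |
| theta | 3.00 | 19.3 | 3.4 | 4.2 |
| theta | 6.00 | 26.4 | 1.1 | 0 |
| theta | 10.0 | 26.5 | 2.7 | 0 |
| theta | 12.0 | 26.3 | 1.6 | 0 |
| epsilon | 1.50 | 11.9 | 2.0 | 22.5 |
| epsilon | 4.00 | 36.2 | 1.2 | 2.2 |
| epsilon | 8.00 | 40.7 | 2.0 | 0 |
| epsilon | 12.0 | 39.6 | 2.5 | 0 |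

(standard deviation of a reading: 1 percentage point)

- the earlier runs were read with a standard deviation of 1 percentage point
- at the start none of the solid first nucleophile is in solution

* the flask that comes out highest in amount of solvolysis product, in percent of the substrate charged; "all alike" if 1.5 percentage points covers them all (north-east / south-west / north / all alike)
* amount of solvolysis product at the end, in percent of the substrate charged, north-east
* amount of solvolysis product at the end, in percent of the substrate charged, south-west
* amount of solvolysis product at the end, in percent of the substrate charged, north

1. I started from an invariant: substrate and second nucleophile were charged equally, so I supposed that the substrate missing from the readings sat in a capture product of the second nucleophile, and that protic impurity quenched that nucleophile. Once substrate and second nucleophile were used up, solvolysis product plus target then had to equal the quenched share, the part of the second nucleophile lost to the impurity, which the last readings of gamma and theta put at 28.7%.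

2. Delta, a separate run with less solid, summed to 28.8% in its last reading by the same count, so the readings of these runs agreed and my first way, copying the plateau, put the north-east solvolysis product near delta's 27.6%.

3. Copying the plateau treated the share as a property of the charges, but the balance contains no clock, so my second way supposed that quenching proceeded while second nucleophile waited for substrate.

4. Epsilon's 22.5% at 1.50 min gave a substrate lifetime of 1.01 min, so I treated the quench as pseudo-first-order at 0.336 /min.

5. With 0.40 M of impurity, that clock gave 49.2%, more than the 42.4% read in epsilon, so it ran high and needed scaling by that ratio.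

6. For north, I took feeding substrate over 3.0 min to stretch the mean wait to 2.51 min, which gave an estimated share of 57.0%, or 49.1% after scaling. Taking off delta's target left 47.9% of solvolysis product. I had no such clock for south-west.

7. The forecast gave north-east 27%, south-west 32% and north 26.8%, and named south-west as highest, holding that “Path independence means feeding substrate leaves the yield unchanged”. My north stood above its figure.

8. North gave 46.3%, above south-west's 37.5% and north-east's 27.0%. The mechanism, with its constants, was this:

    first nucleophile + intermediate → target (k = 1.50 /M/s)
    intermediate → solvolysis product (k = 0.0210 /s)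
    solid first nucleophile ⇌ first nucleophile, rate k3*(cs3 - [first nucleophile]) while solid is left; crystals form when [first nucleophile] > cs3 (solubility = 14.0 mM, k = 0.00160 /s)
    second nucleophile + protic impurity → quenched reagent (k = 0.0460 /M/s)
    substrate → intermediate (k = 0.0170 /s)
    second nucleophile + intermediate → other capture product (k = 2.50 /M/s)

9. At 15.0 min, north kept 50% of its impurity, and solvolysis product plus target came to 49.9%, which was 1.74 times the carried quenched share of 28.7%. In the neighbour of north-east charged with 0.080 M of second nucleophile, the balance called for the substrate unmatched by second nucleophile, 60.0% of the charge, plus a quenched 7.48%, and that flask held 67.5% as solvolysis product and target.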